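**Retrosynthetic overview**
1. The butenolide is formed last, by acylation/intramolecular Wittig of α-hydroxy ketone 28 with Ph3P=C=C=O; the ketone oxygen it consumes is the former ring oxygen of a dihydropyran.
2. Key disconnection: the CH2–C(CH3)= bond of the olefin nearer the lactone, made by a three-component Cu(I) 1,2-metallate rearrangement (C16 homoallyllithium + 6-lithiated dihydropyran 21 + MeI) that opens a temporary ring.
3. Enabling feature: the methyl-bearing olefinic carbon and butenolide C4 are 1,5-related through =CH–CH2–CH2–, and C4 can carry oxygen (as C=O) before the lactone exists. This C(sp2)···C–O array is a ring-opened 3,4-dihydro-2H-pyran, and the methyl cis to that chain is what inversion plus MeI capture delivers.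
4. The left half is built by the same logic one isoprene unit earlier: (cyclohexenyl)ethyllithium from iodide 12 + lithiated 2,3-dihydrofuran + MeI.
5. The carbocycle comes first: Birch reductive alkylation of o-anisic acid gives a 2-substituted cyclohexenone; Cu-catalysed asymmetric methyl addition/enolate methylation sets both stereocentres; enol triflate methylation installs the ring olefin.

Key step: step 10

Assumptions: (i) commercial racemic (3,4-dihydro-2H-pyran-2-yl)methanol is used; its stereocentre becomes the ketone carbon in step 11, so 21, 22, 24, 25 and 26 are drawn without configuration there. (ii) In step 2 the ligand antipode is taken that delivers methyl to give the (3R) centre.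

**Step 1**
Reactants: 1 2-methoxybenzoic acid; 2 benzyl 2-bromoethyl ether
Product: 5 2-[2-(benzyloxy)ethyl]cyclohex-2-en-1-one, via Birch dianion 3 (not isolated), via alkylated dienoic acid 4 (not isolated)
Conditions: Li (3.2 equiv), NH3(l)/THF, −78 °C; 2 (2 equiv), −78 → −33 °C; evaporate NH3; 2 M HCl, THF, 60 °C
Reagents that add atoms: water, O
Why: Birch reductive alkylation of o-anisic acid (C1-alkylation of the carboxylate-stabilised dianion), then acid hydrolysis of the enol ether, decarboxylation of the β-keto acid and conjugation, is the standard entry to 2-alkylcyclohex-2-enones.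

**Step 2**
Reactants: 5 2-[2-(benzyloxy)ethyl]cyclohex-2-en-1-one
Product: 7 (2R,3R)-2-[2-(benzyloxy)ethyl]-2,3-dimethylcyclohexan-1-one, via aluminium enolate 6 (not isolated)
Conditions: Me3Al (1.5 equiv), CuTC (2 mol %), chiral phosphoramidite (4 mol %), Et2O, −30 °C; then MeLi (1.5 equiv), MeI (4 equiv), THF/DMPU, −30 → 0 °C
Reagents that add atoms: trimethylaluminium, C[Al](C)C; iodomethane, CI
Why: Cu-catalysed asymmetric conjugate addition of Me3Al to an α-substituted cyclohexenone should set C3 (R) under ligand control; the regiodefined aluminium enolate, activated as its lithium aluminate, should be C-methylated by axial attack anti to the pseudoaxial C3 methyl (A1,2 strain), giving the trans-dimethyl quaternary centre (2R).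

**Step 3**
Reactants: 7 (2R,3R)-2-[2-(benzyloxy)ethyl]-2,3-dimethylcyclohexan-1-one
Product: 9 (5R,6R)-6-[2-(benzyloxy)ethyl]-5,6-dimethylcyclohex-1-en-1-yl trifluoromethanesulfonate, via potassium enolate 8 (not isolated)
Conditions: KHMDS, THF, −78 °C; PhNTf2, −78 → 0 °C
Reagents that add atoms: N-phenylbis(trifluoromethanesulfonimide), O=S(=O)(N(c1ccccc1)S(=O)(=O)C(F)(F)F)C(F)(F)F
Why: The ketone has only one enolisable α-position (C6), so enolate O-triflation should be regiospecific and leave both stereocentres untouched.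

**Step 4**
Reactants: 9 (5R,6R)-6-[2-(benzyloxy)ethyl]-5,6-dimethylcyclohex-1-en-1-yl trifluoromethanesulfonate
Product: 10 benzyl 2-[(1R,6R)-1,2,6-trimethylcyclohex-2-en-1-yl]ethyl ether
Conditions: MeMgBr (1.5 equiv), Fe(acac)3 (5 mol %), THF/NMP, −30 → 0 °C
Reagents that add atoms: methylmagnesium bromide, C[Mg]Br
Why: Iron-catalysed cross-coupling of an alkenyl triflate with MeMgBr should replace OTf by methyl with retention of the olefin position, giving the ring C(CH3)=CH unit next to the quaternary carbon.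

**Step 5**
Reactants: 10 benzyl 2-[(1R,6R)-1,2,6-trimethylcyclohex-2-en-1-yl]ethyl ether
Product: 11 2-[(1R,6R)-1,2,6-trimethylcyclohex-2-en-1-yl]ethan-1-ol
Conditions: LiDBB, THF, −78 °C; aq. NH4Cl
Reagents that add atoms: none
Why: Reductive cleavage of the benzylic C–O bond by an arene radical anion should free the alcohol without touching the isolated trisubstituted olefin.

**Step 6**
Reactants: 11 2-[(1R,6R)-1,2,6-trimethylcyclohex-2-en-1-yl]ethan-1-ol
Product: 12 (5R,6R)-6-(2-iodoethyl)-1,5,6-trimethylcyclohex-1-ene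
Conditions: I2, PPh3, imidazole, CH2Cl2, 0 °C → rt
Reagents that add atoms: iodine, II
Why: Appel-type iodination of a primary alcohol proceeds by SN2 on the alkoxyphosphonium ion under non-acidic conditions that the olefin tolerates.

**Step 7**
Reactants: 12 (5R,6R)-6-(2-iodoethyl)-1,5,6-trimethylcyclohex-1-ene; 13 2,3-dihydrofuran
Product: 18 (3E)-4-methyl-6-[(1R,6R)-1,2,6-trimethylcyclohex-2-en-1-yl]hex-3-en-1-ol, via 5-lithio-2,3-dihydrofuran 14 (not isolated), via alkyllithium 15 (not isolated), via mixed cuprate 16 (not isolated), via alkenylcopper alkoxide 17 (not isolated)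
Conditions: 13 (1.3 equiv), t-BuLi, THF/pentane, −78 → 0 °C; 12, t-BuLi (2.1 equiv), Et2O/pentane, −78 °C; CuBr·SMe2 (1 equiv), Et2O/Me2S, −78 °C → rt; MeI (5 equiv), DMPU, 0 °C → rt; aq. NH4Cl/NH3
Reagents that add atoms: iodomethane, CI
Why: Copper-mediated 1,2-metallate rearrangement of the α-alkoxyalkenyl cuprate should transfer the alkyl group to the enol ether carbon with inversion and ring opening, and methylation of the alkenylcopper with retention should give the E-trisubstituted homoallylic alcohol.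

**Step 8**
Reactants: 18 (3E)-4-methyl-6-[(1R,6R)-1,2,6-trimethylcyclohex-2-en-1-yl]hex-3-en-1-ol
Product: 19 (5R,6R)-6-[(3E)-6-iodo-3-methylhex-3-en-1-yl]-1,5,6-trimethylcyclohex-1-ene
Conditions: I2, PPh3, imidazole, CH2Cl2, 0 °C → rt
Reagents that add atoms: iodine, II
Why: Appel-type iodination of the primary homoallylic alcohol should proceed without olefin isomerisation.

**Step 9**
Reactants: 20 (3,4-dihydro-2H-pyran-2-yl)methanol (racemic)
Product: 21 2-{[(triisopropylsilyl)oxy]methyl}-3,4-dihydro-2H-pyran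
Conditions: TIPSCl, imidazole, DMF, rt
Reagents that add atoms: chlorotriisopropylsilane, CC(C)[Si](Cl)(C(C)C)C(C)C
Why: Standard silylation under basic conditions preserves the acid-labile enol ether; TIPS is chosen because it resists t-BuLi in the following vinylic lithiation, as in C1-lithiation of silylated glycals.

**Step 10**
Reactants: 19 (5R,6R)-6-[(3E)-6-iodo-3-methylhex-3-en-1-yl]-1,5,6-trimethylcyclohex-1-ene; 21 2-{[(triisopropylsilyl)oxy]methyl}-3,4-dihydro-2H-pyran
Product: 26 (5E,9E)-6,10-dimethyl-1-[(triisopropylsilyl)oxy]-12-[(1R,6R)-1,2,6-trimethylcyclohex-2-en-1-yl]dodeca-5,9-dien-2-ol (C2 epimers), via lithiated dihydropyran 22 (not isolated), via homoallyllithium 23 (not isolated), via mixed cuprate 24 (not isolated), via alkenylcopper alkoxide 25 (not isolated)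
Conditions: 21 (1.3 equiv), t-BuLi, THF, −78 → 0 °C; 19, t-BuLi (2.1 equiv), Et2O/pentane, −78 °C; CuBr·SMe2 (1 equiv), Et2O/Me2S, −78 °C → rt; MeI (5 equiv), DMPU, 0 °C → rt; aq. NH4Cl/NH3
Reagents that add atoms: iodomethane, CI
Why: Lithiated enol ether 22 and homoallyllithium 23 combine on copper(I) to the mixed cuprate 24, in which the alkyl group migrates from copper to the oxygen-bearing sp2 carbon with expulsion of the ring oxygen as alkoxide (1,2-metallate rearrangement), and the resulting alkenylcopper 25 is methylated by MeI with retention. The closest known reaction type is the copper-mediated 1,2-metallate rearrangement of α-lithiated 2,3-dihydrofurans and 3,4-dihydro-2H-pyrans with alkylcuprates followed by alkylation, used iteratively for E-trisubstituted isoprenoid olefins. No ring is closed; the temporary dihydropyran ring is opened, and no stereocentre is created (the carbinol carbon of racemic 21 is carried as an epimeric mixture and erased in step 11). The new olefin geometry is controlled by the ring: migration occurs with inversion at the sp2 carbon (in-plane backside displacement of the endocyclic C–O bond), so the incoming chain ends trans, and copper and then methyl cis, to the CH2CH2 chain, which is the E-isomer. The step needs alkyl rather than alkenyl transfer and complete migration before methylation; the α-alkoxyalkenyl ligand is the only acceptor on copper, MeI is added only after warming, and the TIPS ether survives the lithiation. In one operation the step should join C16 and C6 fragments, install the vinylic methyl, fix the olefin geometry and unveil the oxygen needed for the butenolide.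

**Step 11**
Reactants: 26 (5E,9E)-6,10-dimethyl-1-[(triisopropylsilyl)oxy]-12-[(1R,6R)-1,2,6-trimethylcyclohex-2-en-1-yl]dodeca-5,9-dien-2-ol
Product: 27 (5E,9E)-6,10-dimethyl-1-[(triisopropylsilyl)oxy]-12-[(1R,6R)-1,2,6-trimethylcyclohex-2-en-1-yl]dodeca-5,9-dien-2-one
Conditions: Dess–Martin periodinane, NaHCO3, CH2Cl2, 0 °C → rt
Reagents that add atoms: none
Why: Buffered Dess–Martin oxidation of the only free (secondary) alcohol should give the α-silyloxy ketone without affecting the olefins, and converges the epimers to one compound.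

**Step 12**
Reactants: 27 (5E,9E)-6,10-dimethyl-1-[(triisopropylsilyl)oxy]-12-[(1R,6R)-1,2,6-trimethylcyclohex-2-en-1-yl]dodeca-5,9-dien-2-one
Product: 28 (5E,9E)-1-hydroxy-6,10-dimethyl-12-[(1R,6R)-1,2,6-trimethylcyclohex-2-en-1-yl]dodeca-5,9-dien-2-one
Conditions: HF·pyridine, pyridine/THF, 0 °C → rt
Reagents that add atoms: none
Why: Fluoride-driven Si–O cleavage under buffered, non-basic conditions should release the primary α-ketol without base-induced ketol isomerisation.

**Step 13**
Reactants: 28 (5E,9E)-1-hydroxy-6,10-dimethyl-12-[(1R,6R)-1,2,6-trimethylcyclohex-2-en-1-yl]dodeca-5,9-dien-2-one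
Product: 29 4-[(3E,7E)-4,8-dimethyl-10-[(1R,6R)-1,2,6-trimethylcyclohex-2-en-1-yl]deca-3,7-dien-1-yl]furan-2(5H)-one
Conditions: Ph3P=C=C=O (1.2 equiv), toluene, 80 °C
Reagents that add atoms: (triphenylphosphoranylidene)ketene, O=C=C=P(c1ccccc1)(c1ccccc1)c1ccccc1
Why: Addition of the hydroxyl to the cumulated ylide gives an acyl-stabilised ylide ester that closes on the adjacent ketone by intramolecular Wittig olefination (5-ring, necessarily Z), the established conversion of α-hydroxy ketones into 4-substituted butenolides.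

**Compound list**
1 | 2-methoxybenzoic acid | COc1ccccc1C(=O)O | starting material
2 | benzyl 2-bromoethyl ether | BrCCOCc1ccccc1 | starting material
3 | dilithium 2-methoxy-1,4-dihydrobenzoate dianion (Birch dianion) | [Li+].[Li+].COC1=CCC=CC1=C([O-])[O-] | intermediate (not isolated)
4 | 1-[2-(benzyloxy)ethyl]-2-methoxycyclohexa-2,5-diene-1-carboxylic acid | COC1=CCC=CC1(CCOCc1ccccc1)C(=O)O | intermediate (not isolated)
5 | 2-[2-(benzyloxy)ethyl]cyclohex-2-en-1-one | O=C1CCCC=C1CCOCc1ccccc1 | intermediate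
6 | dimethylaluminium (3R)-2-[2-(benzyloxy)ethyl]-3-methylcyclohex-1-en-1-olate | C[Al](C)OC1=C(CCOCc2ccccc2)[C@H](C)CCC1 | intermediate (not isolated)
7 | (2R,3R)-2-[2-(benzyloxy)ethyl]-2,3-dimethylcyclohexan-1-one | O=C1CCC[C@@H](C)[C@@]1(C)CCOCc1ccccc1 | intermediate
8 | potassium (5R,6R)-6-[2-(benzyloxy)ethyl]-5,6-dimethylcyclohex-1-en-1-olate | [K+].[O-]C1=CCC[C@@H](C)[C@@]1(C)CCOCc1ccccc1 | intermediate (not isolated)
9 | (5R,6R)-6-[2-(benzyloxy)ethyl]-5,6-dimethylcyclohex-1-en-1-yl trifluoromethanesulfonate | O=S(=O)(OC1=CCC[C@@H](C)[C@@]1(C)CCOCc1ccccc1)C(F)(F)F | intermediate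
10 | benzyl 2-[(1R,6R)-1,2,6-trimethylcyclohex-2-en-1-yl]ethyl ether | CC1=CCC[C@@H](C)[C@@]1(C)CCOCc1ccccc1 | intermediate
11 | 2-[(1R,6R)-1,2,6-trimethylcyclohex-2-en-1-yl]ethan-1-ol | CC1=CCC[C@@H](C)[C@@]1(C)CCO | intermediate
12 | (5R,6R)-6-(2-iodoethyl)-1,5,6-trimethylcyclohex-1-ene | CC1=CCC[C@@H](C)[C@@]1(C)CCI | intermediate
13 | 2,3-dihydrofuran | C1=COCC1 | starting material
14 | 5-lithio-2,3-dihydrofuran | [Li]C1=CCCO1 | intermediate (not isolated)
15 | 2-[(1R,6R)-1,2,6-trimethylcyclohex-2-en-1-yl]ethyllithium | CC1=CCC[C@@H](C)[C@@]1(C)CC[Li] | intermediate (not isolated)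
16 | lithium (4,5-dihydrofuran-2-yl){2-[(1R,6R)-1,2,6-trimethylcyclohex-2-en-1-yl]ethyl}cuprate | [Li+].CC1=CCC[C@@H](C)[C@@]1(C)CC[Cu-]C1=CCCO1 | intermediate (not isolated)
17 | lithium (3Z)-4-cuprio-6-[(1R,6R)-1,2,6-trimethylcyclohex-2-en-1-yl]hex-3-en-1-olate | CC1=CCC[C@@H](C)[C@@]1(C)CC/C([Cu])=C/CCO[Li] | intermediate (not isolated)
18 | (3E)-4-methyl-6-[(1R,6R)-1,2,6-trimethylcyclohex-2-en-1-yl]hex-3-en-1-ol | CC1=CCC[C@@H](C)[C@@]1(C)CC/C(C)=C/CCO | intermediate
19 | (5R,6R)-6-[(3E)-6-iodo-3-methylhex-3-en-1-yl]-1,5,6-trimethylcyclohex-1-ene | CC1=CCC[C@@H](C)[C@@]1(C)CC/C(C)=C/CCI | intermediate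
20 | (3,4-dihydro-2H-pyran-2-yl)methanol (racemic) | OCC1CCC=CO1 | starting material
21 | 2-{[(triisopropylsilyl)oxy]methyl}-3,4-dihydro-2H-pyran (racemic) | CC(C)[Si](OCC1CCC=CO1)(C(C)C)C(C)C | intermediate
22 | 6-lithio-2-{[(triisopropylsilyl)oxy]methyl}-3,4-dihydro-2H-pyran | [Li]C1=CCCC(CO[Si](C(C)C)(C(C)C)C(C)C)O1 | intermediate (not isolated)
23 | (3E)-4-methyl-6-[(1R,6R)-1,2,6-trimethylcyclohex-2-en-1-yl]hex-3-en-1-yllithium | CC1=CCC[C@@H](C)[C@@]1(C)CC/C(C)=C/CC[Li] | intermediate (not isolated)
24 | lithium mixed cuprate of 22 and 23 (alkyl and dihydropyran-6-yl on copper) | [Li+].CC1=CCC[C@@H](C)[C@@]1(C)CC/C(C)=C/CC[Cu-]C1=CCCC(CO[Si](C(C)C)(C(C)C)C(C)C)O1 | intermediate (not isolated)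
25 | lithium (5Z,9E)-6-cuprio-10-methyl-1-[(triisopropylsilyl)oxy]-12-[(1R,6R)-1,2,6-trimethylcyclohex-2-en-1-yl]dodeca-5,9-dien-2-olate | CC1=CCC[C@@H](C)[C@@]1(C)CC/C(C)=C/CC/C([Cu])=C/CCC(O[Li])CO[Si](C(C)C)(C(C)C)C(C)C | intermediate (not isolated)
26 | (5E,9E)-6,10-dimethyl-1-[(triisopropylsilyl)oxy]-12-[(1R,6R)-1,2,6-trimethylcyclohex-2-en-1-yl]dodeca-5,9-dien-2-ol (C2 epimers) | CC1=CCC[C@@H](C)[C@@]1(C)CC/C(C)=C/CC/C(C)=C/CCC(O)CO[Si](C(C)C)(C(C)C)C(C)C | intermediate
27 | (5E,9E)-6,10-dimethyl-1-[(triisopropylsilyl)oxy]-12-[(1R,6R)-1,2,6-trimethylcyclohex-2-en-1-yl]dodeca-5,9-dien-2-one | CC1=CCC[C@@H](C)[C@@]1(C)CC/C(C)=C/CC/C(C)=C/CCC(=O)CO[Si](C(C)C)(C(C)C)C(C)C | intermediate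
28 | (5E,9E)-1-hydroxy-6,10-dimethyl-12-[(1R,6R)-1,2,6-trimethylcyclohex-2-en-1-yl]dodeca-5,9-dien-2-one | CC1=CCC[C@@H](C)[C@@]1(C)CC/C(C)=C/CC/C(C)=C/CCC(=O)CO | intermediate
29 | 4-[(3E,7E)-4,8-dimethyl-10-[(1R,6R)-1,2,6-trimethylcyclohex-2-en-1-yl]deca-3,7-dien-1-yl]furan-2(5H)-one | CC1=CCC[C@@H](C)[C@@]1(C)CC/C(C)=C/CC/C(C)=C/CCC1=CC(=O)OC1 | target

**Step count**
Total: 13 steps. Longest linear sequence: 12 steps (steps 1–8, then 10–13); step 9 is a one-step side branch.

**Steps most likely to fail**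

Step 10. The alkyl migration in a six-membered α-alkoxyalkenyl cuprate is slower than in the five-membered series, so thermal decomposition of the mixed cuprate, homocoupling, or protonation in place of methylation may compete. The fallback sets out from 19 and uses the faster five-membered enol ether, attaching the butenolide afterwards by cross-coupling instead of building it by Wittig closure. Iodide 19 is lithiated to 23 and combined with 14 (from 13) and CuBr·SMe2 to the lithium mixed cuprate F1, which should rearrange on warming to the lithium (3Z,7E)-4-cuprio-dienolate F2 and be methylated by MeI to (3E,7E)-4,8-dimethyl-10-[(1R,6R)-1,2,6-trimethylcyclohex-2-en-1-yl]deca-3,7-dien-1-ol F3. Appel iodination gives the homoallylic iodide F4; zinc insertion (Zn dust, LiCl, THF) gives the alkylzinc iodide F5; Negishi coupling of F5 with commercial 4-bromofuran-2(5H)-one (Pd(PPh3)4, THF, rt) forms the butenolide C4–CH2 bond and comes back to the route at 29.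

Step 2. Methyl transfer to an α-branched enone bearing a coordinating ether may proceed with low enantioselectivity, and the methylation may show poor facial selectivity or O-alkylation. The fallback sets out from 5 and replaces catalyst control by a reagent-controlled reduction followed by substrate-controlled steps. CBS reduction ((R)-Me-CBS, BH3·SMe2) should give (S)-2-[2-(benzyloxy)ethyl]cyclohex-2-en-1-ol F6. Hydroxyl-directed Simmons–Smith cyclopropanation (Et2Zn, CH2I2) gives the syn cyclopropyl carbinol (1S,2S,6S)-1-[2-(benzyloxy)ethyl]bicyclo[4.1.0]heptan-2-ol F7, and Dess–Martin oxidation gives the cyclopropyl ketone (1S,6S)-1-[2-(benzyloxy)ethyl]bicyclo[4.1.0]heptan-2-one F8. Li/NH3 cleaves the exocyclic cyclopropane bond (the one overlapping the carbonyl π-system), turning the cyclopropane CH2 into the C3 methyl and giving the regiodefined dilithium enolate–alkoxide F9; the benzyl ether is cleaved in the same operation. Trapping with MeI anti to the C3 methyl gives (2R,3R)-2-(2-hydroxyethyl)-2,3-dimethylcyclohexan-1-one F10. Re-benzylation (benzyl 2,2,2-trichloroacetimidate, TfOH cat.) comes back to the route at 7.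

Step 13. The primary α-ketol may self-condense or isomerise under the warm, basic ylide conditions, or the acylated ylide may fail to close onto the hindered ketone. The fallback sets out from 28 and separates acylation from ring closure. Esterification with diethylphosphonoacetic acid (DCC, DMAP, CH2Cl2, 0 °C) gives the phosphonoacetate ester F11, and intramolecular Horner–Wadsworth–Emmons olefination under mild base (LiCl, DBU, MeCN, rt) closes the butenolide and comes back to the route at 29.

**Further compounds**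
F1 | step 10 | lithium (4,5-dihydrofuran-2-yl){(3E)-4-methyl-6-[(1R,6R)-1,2,6-trimethylcyclohex-2-en-1-yl]hex-3-en-1-yl}cuprate | [Li+].CC1=CCC[C@@H](C)[C@@]1(C)CC/C(C)=C/CC[Cu-]C1=CCCO1
F2 | step 10 | lithium (3Z,7E)-4-cuprio-8-methyl-10-[(1R,6R)-1,2,6-trimethylcyclohex-2-en-1-yl]deca-3,7-dien-1-olate | CC1=CCC[C@@H](C)[C@@]1(C)CC/C(C)=C/CC/C([Cu])=C/CCO[Li]
F3 | step 10 | (3E,7E)-4,8-dimethyl-10-[(1R,6R)-1,2,6-trimethylcyclohex-2-en-1-yl]deca-3,7-dien-1-ol | CC1=CCC[C@@H](C)[C@@]1(C)CC/C(C)=C/CC/C(C)=C/CCO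
F4 | step 10 | (5R,6R)-6-[(3E,7E)-10-iodo-3,7-dimethyldeca-3,7-dien-1-yl]-1,5,6-trimethylcyclohex-1-ene | CC1=CCC[C@@H](C)[C@@]1(C)CC/C(C)=C/CC/C(C)=C/CCI
F5 | step 10 | (3E,7E)-4,8-dimethyl-10-[(1R,6R)-1,2,6-trimethylcyclohex-2-en-1-yl]deca-3,7-dien-1-ylzinc iodide | CC1=CCC[C@@H](C)[C@@]1(C)CC/C(C)=C/CC/C(C)=C/CC[Zn]I
F6 | step 2 | (1S)-2-[2-(benzyloxy)ethyl]cyclohex-2-en-1-ol | O[C@H]1CCCC=C1CCOCc1ccccc1
F7 | step 2 | (1S,2S,6S)-1-[2-(benzyloxy)ethyl]bicyclo[4.1.0]heptan-2-ol | O[C@H]1CCC[C@H]2C[C@@]12CCOCc1ccccc1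
F8 | step 2 | (1S,6S)-1-[2-(benzyloxy)ethyl]bicyclo[4.1.0]heptan-2-one | O=C1CCC[C@H]2C[C@@]12CCOCc1ccccc1
F9 | step 2 | dilithium (3R)-2-(2-oxidoethyl)-3-methylcyclohex-1-en-1-olate | [Li]OC1=C(CCO[Li])[C@H](C)CCC1
F10 | step 2 | (2R,3R)-2-(2-hydroxyethyl)-2,3-dimethylcyclohexan-1-one | O=C1CCC[C@@H](C)[C@@]1(C)CCO
F11 | step 13 | (5E,9E)-6,10-dimethyl-2-oxo-12-[(1R,6R)-1,2,6-trimethylcyclohex-2-en-1-yl]dodeca-5,9-dien-1-yl (diethoxyphosphoryl)acetate | CC1=CCC[C@@H](C)[C@@]1(C)CC/C(C)=C/CC/C(C)=C/CCC(=O)COC(=O)CP(=O)(OCC)OCC
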